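**Retrosynthetic overview**
1. Target ⇐ C11=C12 dehydrogenation of the saturated ketone ⇐ acetylation of the endo C15 alcohol.
2. Key disconnection: one radical chain makes three C–C bonds, C6–C7 (intermolecular), C8–C14 (6-endo) and C13–C16 (5-exo-dig). The pieces are the ring A lactone as a C6 α-acyloxy radical (from a selenide) and an acyclic enynyl α-methylidene ketone.
3. Stereocontrol: C6 from the convex face of the cis-fused lactone; C8/C13 from the C15 carbinol through magnesium chelation; C15 is then turned to endo by retro-aldol/aldol under the same chelation.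
4. Ring order: ring A (proline 6-enolexo aldol) → γ-lactone (lactol closure) → six-membered ketone ring → methylidenecyclopentane ring; the last two (the bicyclo[3.2.1]octane) form in the key step.
5. Fragments: lactone from methyl pent-4-enoate and 5-bromo-2-methylpent-1-ene; acceptor from pent-4-enoyl chloride, vinylmagnesium bromide and 3-(trimethylsilyl)prop-2-ynal.

Assumption: atom labels (C1–C20, O9, O15) follow the kaurane skeleton of the target (C4, C5, C10 in ring A; C6 = lactone CH–O; C8 = quaternary bridgehead; C13 = CH bridgehead; C15 = CH–OAc); 2 and 13 are taken as catalogue chemicals.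

**Route**

Step 1
Reactants: 1 methyl pent-4-enoate; 2 5-bromo-2-methylpent-1-ene
Product: 3 methyl 6-methyl-2-(prop-2-en-1-yl)hept-6-enoate (racemate)
Conditions: LiN(iPr)2, THF, −78 °C; then 2, DMPU, −78 → 0 °C
Reagents that add atoms: none
Why: SN2 alkylation of the lithium ester enolate by a primary bromide; the stereocentre formed (C4) is left racemic because it is flattened again in step 4.

Step 2
Reactants: 3 methyl 6-methyl-2-(prop-2-en-1-yl)hept-6-enoate
Product: 4 methyl 6-oxo-2-(2-oxoethyl)heptanoate (racemate)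
Conditions: O3, CH2Cl2, −78 °C; then Me2S, −78 °C → rt
Reagents that add atoms: ozone, [O-][O+]=O
Why: ozonolysis with reductive work-up cleaves both terminal alkenes, the allyl group giving the aldehyde and the isopropenyl end the methyl ketone; no stereocentre is touched.

Step 3
Reactants: 4 methyl 6-oxo-2-(2-oxoethyl)heptanoate
Product: 6 methyl (2R,3R)-2-(dimethoxymethyl)-3-hydroxy-3-methylcyclohexane-1-carboxylate (C1 epimers), via aldol aldehyde 5 (not isolated)
Conditions: (R)-proline (20 mol %), CH2Cl2, rt; then HC(OMe)3, pyridinium p-toluenesulfonate (5 mol %), rt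
Reagents that add atoms: trimethyl orthoformate, COC(OC)OC
Why: List-type proline-catalysed 6-enolexo aldol in which the aldehyde enamine attacks the methyl ketone through the hydrogen-bonded chair (Houk–List) transition state, giving the trans β-hydroxy aldehyde with C5 and C10 set by the catalyst ((R)-proline gives 2R,3R) for either C4 epimer; the labile aldol is trapped at once as its dimethyl acetal.

Step 4
Reactants: 6 methyl (2R,3R)-2-(dimethoxymethyl)-3-hydroxy-3-methylcyclohexane-1-carboxylate
Product: 7 methyl (1R,2R,3R)-2-(dimethoxymethyl)-3-hydroxy-1,3-dimethylcyclohexane-1-carboxylate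
Conditions: LiN(iPr)2 (2.3 equiv), THF, −78 °C; then MeI, −78 → −20 °C
Reagents that add atoms: iodomethane, CI
Why: ester enolate alkylation (alkoxide/enolate dianion) in which enolisation merges both C4 epimers and MeI enters trans to the neighbouring CH(OMe)2 group and away from the axial C10 methyl, so the quaternary centre forms with CO2Me cis to C6 (1R).

Step 5
Reactants: 7 methyl (1R,2R,3R)-2-(dimethoxymethyl)-3-hydroxy-1,3-dimethylcyclohexane-1-carboxylate
Product: 8 (3aR,4R,7aR)-3,4-dihydroxy-4,7a-dimethylhexahydro-2-benzofuran-1(3H)-one (lactol; C3 epimers)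
Conditions: LiSPr, DMF, 60 °C; then 1 M HCl, THF, rt
Reagents that add atoms: water, O
Why: SN2 demethylation of the hindered methyl ester by thiolate (Bartlett–Johnson) followed by acetal hydrolysis, after which the cis aldehyde acid closes to the γ-lactol (pseudo-acid); both C6 epimers serve later.

Step 6
Reactants: 8 (3aR,4R,7aR)-3,4-dihydroxy-4,7a-dimethylhexahydro-2-benzofuran-1(3H)-one
Product: 9 (3aR,4R,7aR)-4-hydroxy-4,7a-dimethyl-3-(phenylselanyl)hexahydro-2-benzofuran-1(3H)-one (C3 epimers)
Conditions: PhSeH, BF3·OEt2 (0.2 equiv), CH2Cl2, −20 °C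
Reagents that add atoms: benzeneselenol, [SeH]c1ccccc1
Why: acid-catalysed exchange at the acyloxy hemiacetal carbon through the acyloxocarbenium ion (pseudo-acid to seleno pseudo-ester), which leaves the tertiary alcohol alone; the C6 configuration does not matter because C6 becomes a radical.

Step 7
Reactants: 10 pent-4-enoyl chloride; 11 vinylmagnesium bromide
Product: 12 hepta-1,6-dien-3-one
Conditions: copper iodide CuI (5 mol %), THF, −78 °C, inverse addition
Reagents that add atoms: none
Why: copper-catalysed acylation of the Grignard reagent (ketone synthesis from an acid chloride), which at −78 °C is faster than addition to the vinyl ketone formed.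

Step 8
Reactants: 12 hepta-1,6-dien-3-one; 13 3-(trimethylsilyl)prop-2-ynal
Product: 15 7-hydroxy-6-methylidenenon-1-en-8-yn-5-one (racemate), via silylated adduct 14 (not isolated)
Conditions: DABCO (0.3 equiv), THF, rt; then Bu4NF, AcOH, THF, 0 °C
Reagents that add atoms: none
Why: Morita–Baylis–Hillman reaction of the vinyl ketone with the activated ynal, then buffered fluoride cleavage of the alkynyl C–Si bond; the carbinol is racemic at this stage.

Step 9
Reactants: 15 7-hydroxy-6-methylidenenon-1-en-8-yn-5-one
Product: 16 (7S)-7-hydroxy-6-methylidenenon-1-en-8-yn-5-one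
Conditions: lipase PS (Burkholderia cepacia), vinyl acetate, t-BuOMe, 30 °C, to ca. 55 % conversion; chromatography
Reagents that add atoms: none
Why: lipase kinetic resolution by acylation (Kazlauskas rule, enone-bearing carbon as large and ethynyl as small group), in which the (R)-alcohol is acetylated and the (S)-alcohol is recovered in high ee.

Step 10
Reactants: 9 (3aR,4R,7aR)-4-hydroxy-4,7a-dimethyl-3-(phenylselanyl)hexahydro-2-benzofuran-1(3H)-one; 16 (7S)-7-hydroxy-6-methylidenenon-1-en-8-yn-5-one
Product: 18 (1R,5R,7R)-7-hydroxy-1-{[(1R,3aR,7R,7aS)-7-hydroxy-3a,7-dimethyl-3-oxooctahydro-2-benzofuran-1-yl]methyl}-6-methylidenebicyclo[3.2.1]octan-2-one, via exo alcohol 17 (not isolated)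
Conditions: 16 (2 equiv), MgBr2·OEt2 (2 equiv), CH2Cl2, 0 °C → rt; Bu3SnH (1.3 equiv) and Et3B/air by syringe pump over 6 h; then Et3N (4 equiv), rt
Reagents that add atoms: none
Why: Proposed new method: Bu3Sn• takes PhSe from 9 and the nucleophilic α-acyloxy C6 radical adds to the CH2 terminus of the MgBr2-activated methylidene ketone on the convex face of the cis-fused lactone, anti to C10 (C6 R); in the resulting α-keto C8 radical magnesium bridges O9 and O15, so the 6-endo attack of the terminal alkene (C8–C14) comes from the face that carries H and not the ethynyl group on C15 (Guindon/Renaud-type chelation control, C8 R); the C13 radical then closes 5-exo-dig onto the alkyne, necessarily cis across the new ring (C13 R), and the vinyl radical takes H from Bu3SnH; Et3N with the same magnesium salt then equilibrates the exo β-hydroxy ketone 17 by retro-aldol/aldol through the C8 enolate to the O9/O15-chelated endo aldolate (C15 R); closest known reactions are Giese additions of anomeric selenide-derived radicals, Curran/Snider 6-endo cyclisations of α-keto radicals, Snider's 6-endo/5-exo-dig tandem to methylidenebicyclo[3.2.1]octanes and MgBr2/Et3N aldol equilibration.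

Step 11
Reactants: 18 (1R,5R,7R)-7-hydroxy-1-{[(1R,3aR,7R,7aS)-7-hydroxy-3a,7-dimethyl-3-oxooctahydro-2-benzofuran-1-yl]methyl}-6-methylidenebicyclo[3.2.1]octan-2-one
Product: 19 (1R,5R,7R)-1-{[(1R,3aR,7R,7aS)-7-hydroxy-3a,7-dimethyl-3-oxooctahydro-2-benzofuran-1-yl]methyl}-6-methylidene-2-oxobicyclo[3.2.1]octan-7-yl acetate
Conditions: Ac2O (1.2 equiv), pyridine, DMAP (5 mol %), CH2Cl2, 0 °C
Reagents that add atoms: acetic anhydride, CC(=O)OC(C)=O
Why: acylation of the secondary allylic alcohol, with the tertiary C10 hydroxyl too hindered to compete under these conditions; no stereocentre changes.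

Step 12
Reactants: 19 (1R,5R,7R)-1-{[(1R,3aR,7R,7aS)-7-hydroxy-3a,7-dimethyl-3-oxooctahydro-2-benzofuran-1-yl]methyl}-6-methylidene-2-oxobicyclo[3.2.1]octan-7-yl acetate
Product: 20 (1R,5S,7R)-1-{[(1R,3aR,7R,7aS)-7-hydroxy-3a,7-dimethyl-3-oxooctahydro-2-benzofuran-1-yl]methyl}-6-methylidene-2-oxobicyclo[3.2.1]oct-3-en-7-yl acetate (CNP0172716.1)
Conditions: 2-iodoxybenzoic acid (2.5 equiv), DMSO/fluorobenzene, 70 °C
Reagents that add atoms: none
Why: Nicolaou-type dehydrogenation of a ketone with 2-iodoxybenzoic acid; the C9 ketone can enolise only towards C11, so only the C11=C12 double bond forms and every stereocentre stays (the C13 descriptor changes from R to S by priority only).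

**Compound list**
1 | methyl pent-4-enoate | C=CCCC(=O)OC | starting material
2 | 5-bromo-2-methylpent-1-ene | C=C(C)CCCBr | starting material
3 | methyl 6-methyl-2-(prop-2-en-1-yl)hept-6-enoate (racemate) | C=CCC(CCCC(C)=C)C(=O)OC | intermediate
4 | methyl 6-oxo-2-(2-oxoethyl)heptanoate (racemate) | COC(=O)C(CC=O)CCCC(C)=O | intermediate
5 | methyl (2R,3R)-2-formyl-3-hydroxy-3-methylcyclohexane-1-carboxylate (C1 epimers) | COC(=O)C1CCC[C@@](C)(O)[C@@H]1C=O | intermediate (not isolated)
6 | methyl (2R,3R)-2-(dimethoxymethyl)-3-hydroxy-3-methylcyclohexane-1-carboxylate (C1 epimers) | COC(=O)C1CCC[C@@](C)(O)[C@@H]1C(OC)OC | intermediate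
7 | methyl (1R,2R,3R)-2-(dimethoxymethyl)-3-hydroxy-1,3-dimethylcyclohexane-1-carboxylate | COC(=O)[C@]1(C)CCC[C@@](C)(O)[C@@H]1C(OC)OC | intermediate
8 | (3aR,4R,7aR)-3,4-dihydroxy-4,7a-dimethylhexahydro-2-benzofuran-1(3H)-one (C3 epimers) | OC1OC(=O)[C@]2(C)CCC[C@@](C)(O)[C@H]12 | intermediate
9 | (3aR,4R,7aR)-4-hydroxy-4,7a-dimethyl-3-(phenylselanyl)hexahydro-2-benzofuran-1(3H)-one (C3 epimers) | c1ccccc1[Se]C1OC(=O)[C@]2(C)CCC[C@@](C)(O)[C@H]12 | intermediate
10 | pent-4-enoyl chloride | C=CCCC(Cl)=O | starting material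
11 | vinylmagnesium bromide | C=C[Mg]Br | starting material
12 | hepta-1,6-dien-3-one | C=CCCC(=O)C=C | intermediate
13 | 3-(trimethylsilyl)prop-2-ynal | C[Si](C)(C)C#CC=O | starting material
14 | 7-hydroxy-6-methylidene-9-(trimethylsilyl)non-1-en-8-yn-5-one (racemate) | C=CCCC(=O)C(=C)C(O)C#C[Si](C)(C)C | intermediate (not isolated)
15 | 7-hydroxy-6-methylidenenon-1-en-8-yn-5-one (racemate) | C=CCCC(=O)C(=C)C(O)C#C | intermediate
16 | (7S)-7-hydroxy-6-methylidenenon-1-en-8-yn-5-one | C=CCCC(=O)C(=C)[C@@H](O)C#C | intermediate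
17 | (1R,5R,7S)-7-hydroxy-1-{[(1R,3aR,7R,7aS)-7-hydroxy-3a,7-dimethyl-3-oxooctahydro-2-benzofuran-1-yl]methyl}-6-methylidenebicyclo[3.2.1]octan-2-one | C=C1[C@@H]2CCC(=O)[C@@](C[C@H]3OC(=O)[C@]4(C)CCC[C@@](C)(O)[C@H]34)(C2)[C@H]1O | intermediate (not isolated)
18 | (1R,5R,7R)-7-hydroxy-1-{[(1R,3aR,7R,7aS)-7-hydroxy-3a,7-dimethyl-3-oxooctahydro-2-benzofuran-1-yl]methyl}-6-methylidenebicyclo[3.2.1]octan-2-one | C=C1[C@@H]2CCC(=O)[C@@](C[C@H]3OC(=O)[C@]4(C)CCC[C@@](C)(O)[C@H]34)(C2)[C@@H]1O | intermediate
19 | (1R,5R,7R)-1-{[(1R,3aR,7R,7aS)-7-hydroxy-3a,7-dimethyl-3-oxooctahydro-2-benzofuran-1-yl]methyl}-6-methylidene-2-oxobicyclo[3.2.1]octan-7-yl acetate | C=C1[C@@H]2CCC(=O)[C@@](C[C@H]3OC(=O)[C@]4(C)CCC[C@@](C)(O)[C@H]34)(C2)[C@@H]1OC(C)=O | intermediate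
20 | (1R,5S,7R)-1-{[(1R,3aR,7R,7aS)-7-hydroxy-3a,7-dimethyl-3-oxooctahydro-2-benzofuran-1-yl]methyl}-6-methylidene-2-oxobicyclo[3.2.1]oct-3-en-7-yl acetate | C=C1[C@@H]2C=CC(=O)[C@@](C[C@H]3OC(=O)[C@]4(C)CCC[C@@](C)(O)[C@H]34)(C2)[C@@H]1OC(C)=O | target

**Step count and risks**
Total step count: 12. Longest linear sequence: 9 steps (steps 1–6 and 10–12).

Steps most likely to fail:

- **Step 10.** Four events run in one chain, so the C8 or C13 radical may be reduced early, chelation control may erode, or the magnesium-mediated epimerisation may stay incomplete. The fallback keeps the C15 centre instead of inverting it. It sets out from 15, whose fast-reacting antipode is obtained in step 9 as (3R)-4-methylidene-5-oxonon-8-en-1-yn-3-yl acetate F1. F1 and 9 are joined in the same tin hydride chain but without Lewis acid (Bu3SnH, azobis(isobutyronitrile), benzene, 80 °C, syringe pump). In this non-chelated mode the acetoxy group is expected to lie anti to the forming C8–C14 bond with the slim ethynyl group on the acyl side, which would give the endo acetate directly; the diastereoselectivity is less certain than under chelation. The route is rejoined at 19.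

- **Step 3.** A ketone is the aldol acceptor and the enamine carbon is flanked by a branched centre, so rate, chemoselectivity or ee may fall short. The fallback replaces asymmetric catalysis by resolution and sets out from 4. Pyrrolidine/AcOH followed by the same acetalisation gives racemic methyl (2R*,3R*)-2-(dimethoxymethyl)-3-hydroxy-3-methylcyclohexane-1-carboxylate F2. Methylation as in step 4 gives racemic methyl (1R*,2R*,3R*)-2-(dimethoxymethyl)-3-hydroxy-1,3-dimethylcyclohexane-1-carboxylate F3. Preparative supercritical-fluid chromatography on a chiral stationary phase separates the antipodes, and the (1R,2R,3R) one rejoins the route at 7.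

- **Step 4.** The dianion alkylation has to set a quaternary centre with high facial selectivity on an open cyclohexane.

Further compounds
F1 | step 10 | (3R)-4-methylidene-5-oxonon-8-en-1-yn-3-yl acetate | C=CCCC(=O)C(=C)[C@H](OC(C)=O)C#C
F2 | step 3 | methyl (2R*,3R*)-2-(dimethoxymethyl)-3-hydroxy-3-methylcyclohexane-1-carboxylate (racemate, C1 epimers) | COC(=O)C1CCC[C@@](C)(O)[C@@H]1C(OC)OC.COC(=O)C1CCC[C@](C)(O)[C@H]1C(OC)OC
F3 | step 3 | methyl (1R*,2R*,3R*)-2-(dimethoxymethyl)-3-hydroxy-1,3-dimethylcyclohexane-1-carboxylate (racemate) | COC(=O)[C@]1(C)CCC[C@@](C)(O)[C@@H]1C(OC)OC.COC(=O)[C@@]1(C)CCC[C@](C)(O)[C@H]1C(OC)OC
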